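**Retrosynthetic overview**
- The strategy rests on the homoallylic array O6–C6–C7–C11(=C13) of the trans-fused α-methylene-γ-lactone on the ten-membered carbocycle C1–C10: it is the retron of a [2,3]-Wittig shift of an ether joining O6 to C13.
- Late steps: angelate on O9 and acetate on O8 by acylation; lactone ring by oxidation at C12 of a C6/C12 diol.
- Core: the C6–C7 bond by transannular [2,3]-Wittig ring contraction of a 13-membered bis-allylic ether; the O–C6 bond of that ether by Williamson macrocyclization.
- Chain: C7=C11 by oxa-Michael/Horner–Wadsworth–Emmons olefination, C9–C10 by Nozaki–Hiyama–Kishi coupling, C1=C10 by Z-selective iodo-olefination of a geranyl acetate-derived aldehyde.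
- Ring order: 13-membered ether ring first, then the ten-membered carbocycle by contraction, then the five-membered lactone; C8 comes from (R)-glyceraldehyde acetonide, C9 from a Felkin–Anh-type reduction, C6 and C7 from the rearrangement.

Key step: step 17

Assumption: germacranolide numbering is used throughout (ring C1–C10, lactone oxygen on C6, C11 on C7, C12 the lactone carbonyl, C13 the exocyclic methylene, C14 on C10, C15 on C4); the epoxide carbon of 2 is racemic, which is immaterial because it is excised in step 2.

Step 1
Reactants: 1 geranyl acetate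
Product: 2 6,7-epoxygeranyl acetate
Conditions: mCPBA (1.05 equiv), NaHCO3, CH2Cl2, 0 °C
Reagents that add atoms: mCPBA, O=C(OO)c1cccc(Cl)c1
Why: Prilezhaev epoxidation should select the electron-rich remote trisubstituted olefin, because the 2,3-olefin is deactivated by the allylic acetate.

Step 2
Reactants: 2 6,7-epoxygeranyl acetate
Product: 4 (E)-6-acetoxy-4-methylhex-4-enal, via 6,7-diol 3 (not isolated)
Conditions: H5IO6 (1.2 equiv), THF/H2O, 0 °C
Reagents that add atoms: none
Why: acid-mediated epoxide hydrolysis (water enters at the tertiary carbon, so the aldehyde keeps the epoxide oxygen) followed by Malaprade glycol cleavage should release acetone and the C1 aldehyde without touching the acetate.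

Step 3
Reactants: 4 (E)-6-acetoxy-4-methylhex-4-enal; 5 ethyltriphenylphosphonium bromide
Product: 9 (2E,6Z)-7-iodo-3-methylocta-2,6-dienyl acetate, via ethylidenetriphenylphosphorane 6 (not isolated), via (1-iodoethyl)triphenylphosphonium iodide 7 (not isolated), via (1-iodoethylidene)triphenylphosphorane 8 (not isolated)
Conditions: 5, n-BuLi, THF, 0 °C; I2, −78 °C; NaN(SiMe3)2, −20 °C; 4, −78 °C to rt
Reagents that add atoms: iodine, II
Why: Stork–Zhao iodo-olefination, in which the α-iodo ylide should add to the aldehyde under kinetic control to give the (Z)-2-iodo-2-alkene (iodine cis to the chain) far faster than it attacks the acetate at low temperature.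

Step 4
Reactants: 9 (2E,6Z)-7-iodo-3-methylocta-2,6-dienyl acetate; 10 (R)-2,3-O-isopropylideneglyceraldehyde
Product: 12 C9 carbinol as a mixture of C9 epimers, via alkenylchromium dichloride 11 (not isolated)
Conditions: CrCl2 (4 equiv), NiCl2 (2 mol %), DMSO/THF, rt
Reagents that add atoms: none
Why: Nozaki–Hiyama–Kishi coupling, in which nickel-catalysed activation of the C–I bond and transfer to trivalent chromium should give an alkenylchromium that adds only to the aldehyde with retention of the Z geometry; the C9 epimers (anti expected to prevail) are carried on together because C9 is reset in steps 5 and 6.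

Step 5
Reactants: 12 C9 carbinol (epimer mixture)
Product: 13 C9 enone
Conditions: Dess–Martin periodinane, NaHCO3, CH2Cl2, 0 °C to rt
Reagents that add atoms: none
Why: Dess–Martin oxidation under buffered conditions should converge both epimers on one α'-alkoxy enone without epimerizing C8, isomerizing the Z olefin or opening the acetonide.

Step 6
Reactants: 13 C9 enone
Product: 14 (8R,9R) syn allylic alcohol
Conditions: LiBH(s-Bu)3 (1.2 equiv), THF, −78 °C; then H2O
Reagents that add atoms: none
Why: Felkin–Anh-type 1,2-reduction, in which the bulky non-chelating hydride should attack anti to the C8–O bond past the C8 hydrogen and so give the 8,9-syn carbinol (9R), 1,2-addition being favoured on this α-methyl, β-substituted enone.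

Step 7
Reactants: 14 (8R,9R) syn allylic alcohol
Product: 15 C9 tert-butyldimethylsilyl ether
Conditions: TBSOTf, 2,6-lutidine, CH2Cl2, −78 to 0 °C
Reagents that add atoms: tert-butyldimethylsilyl triflate, CC(C)(C)[Si](C)(C)OS(=O)(=O)C(F)(F)F
Why: silylation with the silyl triflate should cap the hindered secondary allylic alcohol while acetonide and acetate stay inert.

Step 8
Reactants: 15 C9 tert-butyldimethylsilyl ether
Product: 16 C7/C8 diol
Conditions: PPTS (0.2 equiv), MeOH, 40 °C
Reagents that add atoms: none
Why: acid-catalysed transketalization should remove the terminal acetonide as 2,2-dimethoxypropane under conditions that a hindered secondary TBS ether and an acetate tolerate.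

Step 9
Reactants: 16 C7/C8 diol
Product: 17 C7/C8 bis(triethylsilyl) ether
Conditions: TESOTf (2.5 equiv), 2,6-lutidine, CH2Cl2, −78 °C
Reagents that add atoms: triethylsilyl triflate, CC[Si](CC)(CC)OS(=O)(=O)C(F)(F)F
Why: exhaustive silylation should place a labile triethylsilyl group on both hydroxyls, which differentiates O8 (TES) from O9 (TBS) for the end game.

Step 10
Reactants: 17 C7/C8 bis(triethylsilyl) ether
Product: 18 C7 aldehyde
Conditions: (COCl)2 (4 equiv), DMSO (8 equiv), CH2Cl2, −78 to −40 °C; Et3N, −78 to 0 °C
Reagents that add atoms: none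
Why: Swern oxidation of a primary triethylsilyl ether, in which the chlorosulfonium salt should desilylate only the unhindered primary ether and oxidize it in the same pot, leaving the secondary TES and TBS ethers in place; the α-silyloxy aldehyde is used crude to protect C8.

Step 11
Reactants: 18 C7 aldehyde; 19 ethyl 2-(diethoxyphosphoryl)acrylate
Product: 21 (E)-enoate carrying the 4-methoxybenzyloxymethyl branch on C11, via sodium phosphonate carbanion 20 (not isolated)
Conditions: 4-methoxybenzyl alcohol, NaH, THF, 0 °C; 19, 0 °C; then 18, −78 to 0 °C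
Reagents that add atoms: 4-methoxybenzyl alcohol, COc1ccc(CO)cc1
Why: oxa-Michael addition of the alkoxide to the vinylphosphonate should give the stabilized phosphonate carbanion, which undergoes Horner–Wadsworth–Emmons olefination with the α-branched aldehyde to place the ester trans to C8 (E); the alkoxide is consumed before the aldehyde is added, which spares the acetate.

Step 12
Reactants: 21 (E)-enoate
Product: 22 C6 allylic alcohol
Conditions: K2CO3 (0.2 equiv), EtOH, 0 °C to rt
Reagents that add atoms: none
Why: base-catalysed transesterification should cleave the unhindered primary acetate much faster than the hindered conjugated ester, ethanol as solvent keeping the ethyl ester unchanged.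

Step 13
Reactants: 22 C6 allylic alcohol
Product: 24 C6 allylic chloride, via allylic mesylate 23 (not isolated)
Conditions: MsCl, 2,4,6-collidine, LiCl, DMF, 0 °C
Reagents that add atoms: lithium chloride, [Li+].[Cl-]
Why: mesylation followed by SN2 displacement with chloride in the same flask should give the primary allylic chloride without allylic transposition or loss of the E geometry.

Step 14
Reactants: 24 C6 allylic chloride
Product: 25 seco chloro alcohol
Conditions: i-Bu2AlH (2.5 equiv), CH2Cl2, −78 °C; aq. potassium sodium tartrate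
Reagents that add atoms: none
Why: 1,2-reduction of the enoate by the aluminium hydride should give the C13 allylic alcohol while allylic chloride, silyl ethers and PMB ether are inert at low temperature.

Step 15
Reactants: 25 seco chloro alcohol
Product: 27 13-membered bis-allylic ether, via sodium alkoxide 26 (not isolated)
Conditions: NaH (3 equiv), Bu4NI (cat.), THF, 0.002 M, slow addition, 45 °C
Reagents that add atoms: none
Why: intramolecular Williamson etherification, in which the primary C13 alkoxide should displace the primary allylic chloride at C6 by SN2 under high dilution, a ring size known to close well for this kind of ether; the alkoxide lies trans to C8 across the olefin and cannot reach the C8 silyl group.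

Step 16
Reactants: 27 13-membered bis-allylic ether
Product: 28 13-membered ether with free C12 hydroxymethyl
Conditions: DDQ (1.3 equiv), CH2Cl2/pH 7 buffer, 0 °C
Reagents that add atoms: none
Why: oxidative cleavage of the electron-rich 4-methoxybenzyl ether should free the C12 hydroxyl, removing the acidic benzylic position before the carbanion step, while silyl ethers and ring olefins are untouched.

Step 17
Reactants: 28 13-membered ether with free C12 hydroxymethyl
Product: 31 germacradiene diol, via lithium alkoxide 29 (not isolated), via C6-lithiated alkoxide 30 (not isolated)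
Conditions: n-BuLi (3 equiv), THF, −78 to −25 °C; then H2O
Reagents that add atoms: none
Why: The first equivalent of n-BuLi gives the C12 lithium alkoxide 29 and a further equivalent removes an allylic α-oxy proton at C6 to give 30, in which C6 bonds to C7 while the O–C13 bond breaks and the C11=C13 methylene appears, a concerted suprafacial [2,3]-Wittig shift through a five-membered envelope (C6, O, C13, C11, C7). The closest known reaction type is the [2,3]-Wittig ring contraction of 13-membered bis-allylic ethers to cyclodeca-1,5-dienols. The ten-membered carbocycle (C1 to C10) is closed transannularly by ring contraction, with O, C13 and C11 extruded from the 13-membered ring, so no end-to-end cyclization is involved and both trisubstituted ring olefins stay as they are. C6 and C7 are created together: the E geometry of the ring olefin C7=C11 should give the anti relation of O6 and C8 across the new bond (the later trans-fused lactone), and allylic 1,3-strain with the C12 arm holds the C8 hydrogen in the olefin plane so that C6 bonds to the face of C7 opposite the C8 silyloxy group, the face on which the chain through C9 lies, which corresponds to (6R,7S). The step needs lithiation at C6 and not at C13, and a [2,3] and not a [1,2] shift: the lithium alkoxide on C12 disfavours a second negative charge on the allyl unit C13–C11–C7 that carries it, C13 is flanked by the fully substituted C11, and low temperature with lithium as counter-ion favours the concerted path and suppresses silyl migration from O8 to O12.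

Step 18
Reactants: 31 germacradiene diol
Product: 34 bis-silylated α-methylene lactone, via hydroxy enal 32 (not isolated), via lactol 33 (not isolated)
Conditions: TEMPO (0.2 equiv), PhI(OAc)2 (3 equiv), CH2Cl2, rt
Reagents that add atoms: none
Why: nitroxyl-catalysed oxidation should select the primary allylic alcohol, the resulting enal is trapped by the C6 hydroxyl as a lactol and this is oxidized on to the α-methylene-γ-lactone, trans-fused because C6 and C7 are already set.

Step 19
Reactants: 34 bis-silylated α-methylene lactone
Product: 35 C8 alcohol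
Conditions: HF·pyridine, pyridine, THF, 0 °C
Reagents that add atoms: none
Why: buffered fluoride desilylation should remove the triethylsilyl ether much faster than the hindered allylic TBS ether and spares the acid-sensitive cyclodecadiene and the conjugated lactone.

Step 20
Reactants: 35 C8 alcohol
Product: 36 C8 acetate
Conditions: Ac2O, pyridine, DMAP (cat.), CH2Cl2, 0 °C to rt
Reagents that add atoms: acetic anhydride, CC(=O)OC(C)=O
Why: nucleophile-catalysed acetylation should esterify the only free hydroxyl.

Step 21
Reactants: 36 C8 acetate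
Product: 37 C9 alcohol
Conditions: HF·pyridine, THF, rt
Reagents that add atoms: none
Why: fluoride desilylation under mildly acidic conditions should free the C9 hydroxyl without base-induced migration of the neighbouring acetate or conjugate addition to the lactone.

Step 22
Reactants: 37 C9 alcohol; 38 angelic acid
Product: 40 target CNP0200690.1, via mixed anhydride 39 (not isolated)
Conditions: 38, 2,4,6-trichlorobenzoyl chloride, Et3N (1 equiv), toluene, rt; then 37, toluene, 80 °C, no DMAP
Reagents that add atoms: none
Why: Yamaguchi-type esterification through the mixed anhydride should transfer the angeloyl group without a nucleophilic catalyst, so the addition–elimination path that turns angelate into tiglate is avoided and the Z olefin is kept.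

**Compound list**
1 | geranyl acetate | CC(C)=CCC/C(C)=C/COC(C)=O | starting material
2 | 6,7-epoxygeranyl acetate, (E)-5-(3,3-dimethyloxiran-2-yl)-3-methylpent-2-enyl acetate, racemic epoxide | CC1(C)OC1CC/C(C)=C/COC(C)=O | intermediate
3 | (E)-6,7-dihydroxy-3,7-dimethyloct-2-enyl acetate | CC(C)(O)C(O)CC/C(C)=C/COC(C)=O | intermediate (not isolated)
4 | (E)-6-acetoxy-4-methylhex-4-enal (C1–C6, C15) | O=CCC/C(C)=C/COC(C)=O | intermediate
5 | ethyltriphenylphosphonium bromide (C10, C14) | CC[P+](c1ccccc1)(c1ccccc1)c1ccccc1.[Br-] | starting material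
6 | ethylidenetriphenylphosphorane | CC=P(c1ccccc1)(c1ccccc1)c1ccccc1 | intermediate (not isolated)
7 | (1-iodoethyl)triphenylphosphonium iodide | CC(I)[P+](c1ccccc1)(c1ccccc1)c1ccccc1.[I-] | intermediate (not isolated)
8 | (1-iodoethylidene)triphenylphosphorane | CC(I)=P(c1ccccc1)(c1ccccc1)c1ccccc1 | intermediate (not isolated)
9 | (2E,6Z)-7-iodo-3-methylocta-2,6-dienyl acetate | CC(=O)OC/C=C(\C)CC/C=C(/C)I | intermediate
10 | (R)-2,3-O-isopropylideneglyceraldehyde (C7–C9) | O=C[C@H]1COC(C)(C)O1 | starting material
11 | (2Z,6E)-8-acetoxy-6-methylocta-2,6-dien-2-ylchromium dichloride (trivalent chromium) | CC(=O)OC/C=C(\C)CC/C=C(/C)[Cr](Cl)Cl | intermediate (not isolated)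
12 | (2E,6Z)-8-[(4R)-2,2-dimethyl-1,3-dioxolan-4-yl]-8-hydroxy-3,7-dimethylocta-2,6-dienyl acetate, both C9 epimers | CC(=O)OC/C=C(\C)CC/C=C(/C)C(O)[C@H]1COC(C)(C)O1 | intermediate
13 | (2E,6Z)-8-[(4R)-2,2-dimethyl-1,3-dioxolan-4-yl]-3,7-dimethyl-8-oxoocta-2,6-dienyl acetate | CC(=O)OC/C=C(\C)CC/C=C(/C)C(=O)[C@H]1COC(C)(C)O1 | intermediate
14 | (2E,6Z,8R)-8-[(4R)-2,2-dimethyl-1,3-dioxolan-4-yl]-8-hydroxy-3,7-dimethylocta-2,6-dienyl acetate (8,9-syn; 8R,9R in ring numbering) | CC(=O)OC/C=C(\C)CC/C=C(/C)[C@@H](O)[C@H]1COC(C)(C)O1 | intermediate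
15 | C9 tert-butyldimethylsilyl ether of 14 | CC(=O)OC/C=C(\C)CC/C=C(/C)[C@@H](O[Si](C)(C)C(C)(C)C)[C@H]1COC(C)(C)O1 | intermediate
16 | C7/C8 diol: C6 acetate, C9 OTBS, free hydroxyls on C8 and C7 | CC(=O)OC/C=C(\C)CC/C=C(/C)[C@@H](O[Si](C)(C)C(C)(C)C)[C@H](O)CO | intermediate
17 | bis(triethylsilyl) ether of 16 (C8 OTES, C7 OTES) | CC(=O)OC/C=C(\C)CC/C=C(/C)[C@@H](O[Si](C)(C)C(C)(C)C)[C@H](O[Si](CC)(CC)CC)CO[Si](CC)(CC)CC | intermediate
18 | C7 aldehyde: C6 acetate, C9 OTBS, C8 OTES, configuration at C8 and C9 as in 14 | CC(=O)OC/C=C(\C)CC/C=C(/C)[C@@H](O[Si](C)(C)C(C)(C)C)[C@H](O[Si](CC)(CC)CC)C=O | intermediate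
19 | ethyl 2-(diethoxyphosphoryl)acrylate (C11–C13) | C=C(C(=O)OCC)P(=O)(OCC)OCC | starting material
20 | sodium salt of ethyl 2-(diethoxyphosphoryl)-3-(4-methoxybenzyloxy)propanoate carbanion | CCOC(=O)[C-](COCc1ccc(OC)cc1)P(=O)(OCC)OCC.[Na+] | intermediate (not isolated)
21 | ethyl (E)-enoate: C7=C11 with CO2Et trans to C8 and CH2OPMB cis to C8; C6 acetate, C9 OTBS, C8 OTES | CC(=O)OC/C=C(\C)CC/C=C(/C)[C@@H](O[Si](C)(C)C(C)(C)C)[C@H](O[Si](CC)(CC)CC)/C=C(\COCc1ccc(OC)cc1)C(=O)OCC | intermediate
22 | C6 allylic alcohol of 21 | OC/C=C(\C)CC/C=C(/C)[C@@H](O[Si](C)(C)C(C)(C)C)[C@H](O[Si](CC)(CC)CC)/C=C(\COCc1ccc(OC)cc1)C(=O)OCC | intermediate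
23 | C6 allylic mesylate of 22 | CS(=O)(=O)OC/C=C(\C)CC/C=C(/C)[C@@H](O[Si](C)(C)C(C)(C)C)[C@H](O[Si](CC)(CC)CC)/C=C(\COCc1ccc(OC)cc1)C(=O)OCC | intermediate (not isolated)
24 | C6 allylic chloride, ethyl ester | ClC/C=C(\C)CC/C=C(/C)[C@@H](O[Si](C)(C)C(C)(C)C)[C@H](O[Si](CC)(CC)CC)/C=C(\COCc1ccc(OC)cc1)C(=O)OCC | intermediate
25 | seco chloro alcohol: C6 chloride, C13 allylic alcohol, C12 OPMB | ClC/C=C(\C)CC/C=C(/C)[C@@H](O[Si](C)(C)C(C)(C)C)[C@H](O[Si](CC)(CC)CC)/C=C(\COCc1ccc(OC)cc1)CO | intermediate
26 | sodium C13 alkoxide of 25 | ClC/C=C(\C)CC/C=C(/C)[C@@H](O[Si](C)(C)C(C)(C)C)[C@H](O[Si](CC)(CC)CC)/C=C(\COCc1ccc(OC)cc1)C[O-].[Na+] | intermediate (not isolated)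
27 | 13-membered bis-allylic ether (ring O, C6, C5, C4, C3, C2, C1, C10, C9, C8, C7, C11, C13; 4E, 1(10)Z, 7(11)Z; C12 OPMB) | C1/C=C(\C)CC/C=C(/C)[C@@H](O[Si](C)(C)C(C)(C)C)[C@H](O[Si](CC)(CC)CC)/C=C(\COCc2ccc(OC)cc2)CO1 | intermediate
28 | 13-membered ether with free C12 hydroxymethyl | C1/C=C(\C)CC/C=C(/C)[C@@H](O[Si](C)(C)C(C)(C)C)[C@H](O[Si](CC)(CC)CC)/C=C(\CO)CO1 | intermediate
29 | lithium C12 alkoxide of 28 | C1/C=C(\C)CC/C=C(/C)[C@@H](O[Si](C)(C)C(C)(C)C)[C@H](O[Si](CC)(CC)CC)/C=C(\C[O-])CO1.[Li+] | intermediate (not isolated)
30 | C6-lithiated lithium alkoxide of 28 (dilithio species) | [CH-]1/C=C(\C)CC/C=C(/C)[C@@H](O[Si](C)(C)C(C)(C)C)[C@H](O[Si](CC)(CC)CC)/C=C(\C[O-])CO1.[Li+].[Li+] | intermediate (not isolated)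
31 | germacradiene diol (6R,7S,8R,9R): C6 hydroxyl, C7 bearing 3-hydroxyprop-1-en-2-yl, C8 OTES, C9 OTBS | O[C@@H]1/C=C(\C)CC/C=C(/C)[C@@H](O[Si](C)(C)C(C)(C)C)[C@H](O[Si](CC)(CC)CC)[C@H]1C(=C)CO | intermediate
32 | hydroxy enal (C12 aldehyde of 31) | O[C@@H]1/C=C(\C)CC/C=C(/C)[C@@H](O[Si](C)(C)C(C)(C)C)[C@H](O[Si](CC)(CC)CC)[C@H]1C(=C)C=O | intermediate (not isolated)
33 | lactol (C12 hemiacetal, either anomer) | C=C1C(O)O[C@@H]2/C=C(\C)CC/C=C(/C)[C@@H](O[Si](C)(C)C(C)(C)C)[C@H](O[Si](CC)(CC)CC)[C@@H]12 | intermediate (not isolated)
34 | bis-silylated α-methylene lactone (C8 OTES, C9 OTBS) | C=C1C(=O)O[C@@H]2/C=C(\C)CC/C=C(/C)[C@@H](O[Si](C)(C)C(C)(C)C)[C@H](O[Si](CC)(CC)CC)[C@@H]12 | intermediate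
35 | C8 alcohol (C9 OTBS) | C=C1C(=O)O[C@@H]2/C=C(\C)CC/C=C(/C)[C@@H](O[Si](C)(C)C(C)(C)C)[C@H](O)[C@@H]12 | intermediate
36 | C8 acetate (C9 OTBS) | C=C1C(=O)O[C@@H]2/C=C(\C)CC/C=C(/C)[C@@H](O[Si](C)(C)C(C)(C)C)[C@H](OC(C)=O)[C@@H]12 | intermediate
37 | C9 alcohol, C8 acetate | C=C1C(=O)O[C@@H]2/C=C(\C)CC/C=C(/C)[C@@H](O)[C@H](OC(C)=O)[C@@H]12 | intermediate
38 | angelic acid, (Z)-2-methylbut-2-enoic acid | C/C=C(/C)C(=O)O | starting material
39 | angelic 2,4,6-trichlorobenzoic anhydride | C/C=C(/C)C(=O)OC(=O)c1c(Cl)cc(Cl)cc1Cl | intermediate (not isolated)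
40 | CNP0200690.1 (6R,7S,8R,9R; 8-acetate, 9-angelate) | C=C1C(=O)O[C@@H]2/C=C(\C)CC/C=C(/C)[C@@H](OC(=O)/C(C)=C\C)[C@H](OC(C)=O)[C@@H]12 | target

**Step count and weak points**
Total step count: 22. Longest linear sequence: 22 steps, from geranyl acetate 1; compounds 5, 10, 19 and 38 are bought.

Steps most likely to fail:

1. Step 17. The base may lithiate C13 under the direction of the neighbouring alkoxide, which would lead to contraction onto C4 or to loss of the C8 silyloxy group by elimination. A [1,2]-shift may compete, facial control at C7 may be insufficient, or the triethylsilyl group may migrate from O8 to the C12 alkoxide. The fallback sets out from 22 and comes back at 34; it closes the ten-membered ring directly at the same C6–C7 bond and so also bypasses the macro-etherification. MnO2 in CH2Cl2 should oxidize the C6 alcohol to the C6 enal F1. DDQ should then remove the PMB group to give the hydroxymethyl enoate F2, and CBr4/PPh3 should give the 2-(bromomethyl)enoate F3. CrCl2 in THF at high dilution (intramolecular Nozaki–Hiyama allylation, a Barbier-type macrocyclization) should form an allylchromium species at the bromomethyl carbon, which adds through C7 to the C6 aldehyde. The resulting alkoxide should close onto the ethyl ester to give 34; the ester carbon then serves as C12 and the bromomethyl carbon as C13. The C6/C7 relation would come from a chair-like cyclic transition state and would have to be confirmed.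

2. Step 6. Hydride delivery may show poor facial selectivity, conjugate reduction may compete, or the strained Z enone made in step 5 may isomerize to E. The fallback sets out from 9 and 10 and comes back at 14 without any new compound. It is an asymmetric Nozaki–Hiyama–Kishi coupling in which CrCl2 is complexed by a chiral oxazoline–sulfonamide ligand (Et3N, THF, NiCl2 as catalyst). The ligand antipode would be chosen by trial to override the substrate bias and deliver the 9R carbinol, so that one reagent-controlled C–C bond formation replaces steps 4 to 6.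

3. Step 22. Acylation of the hindered C9 hydroxyl may be sluggish, the acetyl group may migrate from O8 to O9 under the warm basic conditions, or the angelate may isomerize to the tiglate. The fallback sets out from 37 and comes back at 40. Esterification of 37 with 2-[bis(2,2,2-trifluoroethoxy)phosphoryl]propanoic acid (DCC, catalytic DMAP, CH2Cl2, 0 °C) should give the C9 phosphonopropionate F4. Still–Gennari olefination (KN(SiMe3)2, 18-crown-6, THF, −78 °C, acetaldehyde) should then build the Z-trisubstituted olefin of the angelate on the ester and give 40.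

Further compounds
F1 | step 17 | C6 enal of 22 (ethyl ester and PMB ether retained) | O=C/C=C(\C)CC/C=C(/C)[C@@H](O[Si](C)(C)C(C)(C)C)[C@H](O[Si](CC)(CC)CC)/C=C(\COCc1ccc(OC)cc1)C(=O)OCC
F2 | step 17 | C6 enal with free hydroxymethyl on C11 | O=C/C=C(\C)CC/C=C(/C)[C@@H](O[Si](C)(C)C(C)(C)C)[C@H](O[Si](CC)(CC)CC)/C=C(\CO)C(=O)OCC
F3 | step 17 | C6 enal with bromomethyl on C11 (2-(bromomethyl)enoate) | O=C/C=C(\C)CC/C=C(/C)[C@@H](O[Si](C)(C)C(C)(C)C)[C@H](O[Si](CC)(CC)CC)/C=C(\CBr)C(=O)OCC
F0 | step 6 | none | none
F4 | step 22 | C9 2-[bis(2,2,2-trifluoroethoxy)phosphoryl]propanoate of 37 | C=C1C(=O)O[C@@H]2/C=C(\C)CC/C=C(/C)[C@@H](OC(=O)C(C)P(=O)(OCC(F)(F)F)OCC(F)(F)F)[C@H](OC(C)=O)[C@@H]12
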